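The route rests on disconnecting the C2–C3 bond of ring C. A symmetric 2,6-dimethoxyaryl ketone already contains O1, the carbon that becomes C2 and the 5-OMe of ring A. An aryl(aroyl) carbene generated at C3 from an α-diazo deoxybenzoin can therefore insert into a C–H bond of either ortho methoxy group under a chiral dirhodium carboxylate. That single operation forms C2–C3, closes ring C and sets the C3 stereocentre under neutral conditions, while the untouched methoxy group remains as 5-OMe. The precursor is the bis(triisopropylsilyl)-protected 2-diazo-1-(2,6-dimethoxy-4-silyloxyphenyl)-2-(8-silyloxy-2,2-dimethylchromen-6-yl)ethanone, assembled from an aryllithium and a chromenylacetaldehyde.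

Key step: step 10

Remark: both phenols are carried as triisopropylsilyl (TIPS) ethers, because aryl tert-butyldimethylsilyl ethers are at risk with n-BuLi and with DBU during diazo transfer; the skeletons of the diazoketone and of its insertion product are unchanged by this choice.

Assumption: the sense of induction of the tert-leucinate catalyst at the carbene carbon cannot be predicted with confidence. Rh2(S-PTTL)4, dirhodium tetrakis[N-phthaloyl-(S)-tert-leucinate], is written; its mirror image Rh2(R-PTTL)4 would be used instead if a pilot run shows that it is the one that gives the 3R product.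

Step 1
Reactants: 1 3,5-dimethoxyphenol
Product: 2 (3,5-dimethoxyphenoxy)triisopropylsilane
Conditions: TIPSCl, imidazole, DMF, rt
Reagents that add atoms: chlorotri(propan-2-yl)silane (TIPSCl), CC(C)[Si](Cl)(C(C)C)C(C)C
Why: Imidazole-promoted O-silylation of a phenol is routine, and the TIPS ether is chosen because its bulk keeps n-BuLi away from the positions next to the silyloxy group and it resists DBU in the later diazo transfer.

Step 2
Reactants: 3 3,4-dihydroxybenzaldehyde; 4 3-chloro-3-methylbut-1-yne
Product: 5 3-hydroxy-4-[(2-methylbut-3-yn-2-yl)oxy]benzaldehyde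
Conditions: K2CO3 (1.1 equiv), KI, DMF, 65 °C
Reagents that add atoms: none
Why: Williamson-type O-alkylation: the 4-OH lies para to the formyl group and is the more acidic hydroxyl, so one equivalent of carbonate generates essentially only the 4-phenoxide, which captures the tertiary propargylic electrophile and leaves the 3-OH untouched.

Step 3
Reactants: 5 3-hydroxy-4-[(2-methylbut-3-yn-2-yl)oxy]benzaldehyde
Product: 6 4-[(2-methylbut-3-yn-2-yl)oxy]-3-[(triisopropylsilyl)oxy]benzaldehyde
Conditions: TIPSCl, imidazole, DMF, rt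
Reagents that add atoms: chlorotri(propan-2-yl)silane (TIPSCl), CC(C)[Si](Cl)(C(C)C)C(C)C
Why: Imidazole-promoted O-silylation caps the remaining phenol before the thermal step and installs the same silyl group as on ring A, so that one reagent frees both phenols at the end.

Step 4
Reactants: 6 4-[(2-methylbut-3-yn-2-yl)oxy]-3-[(triisopropylsilyl)oxy]benzaldehyde
Product: 8 2,2-dimethyl-8-[(triisopropylsilyl)oxy]-2H-chromene-6-carbaldehyde, via allenyl phenol 7 (not isolated)
Conditions: N,N-diethylaniline, 190 °C, argon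
Reagents that add atoms: none
Why: Aromatic propargyl Claisen rearrangement: the [3,3] shift can aromatise only at C5, because the other ortho carbon carries the silyloxy group and the para carbon the formyl group, and the allenyl phenol 7 then closes to the 2,2-dimethyl-2H-chromene by 1,5-hydrogen shift and oxa-6π electrocyclisation.

Step 5
Reactants: 8 2,2-dimethyl-8-[(triisopropylsilyl)oxy]-2H-chromene-6-carbaldehyde
Product: 9 {[6-(2-methoxyethenyl)-2,2-dimethyl-2H-chromen-8-yl]oxy}triisopropylsilane (E/Z mixture)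
Conditions: Ph3P(CH2OMe)Cl, KOt-Bu, THF, 0 °C → rt
Reagents that add atoms: (methoxymethyl)triphenylphosphonium chloride, COC[P+](c1ccccc1)(c1ccccc1)c1ccccc1.[Cl-]
Why: Wittig olefination of the non-enolisable aryl aldehyde with methoxymethylenetriphenylphosphorane adds the carbon that becomes C4 of the target, and the E/Z mixture is of no consequence because both isomers hydrolyse to the same aldehyde.

Step 6
Reactants: 9 {[6-(2-methoxyethenyl)-2,2-dimethyl-2H-chromen-8-yl]oxy}triisopropylsilane
Product: 10 2-{2,2-dimethyl-8-[(triisopropylsilyl)oxy]-2H-chromen-6-yl}acetaldehyde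
Conditions: 2 M aq HCl, THF, 45 °C; used without storage
Reagents that add atoms: water, O
Why: Acid-catalysed enol ether hydrolysis (C-protonation, hydration of the oxocarbenium ion, loss of methanol) unmasks the arylacetaldehyde, while aryl TIPS ethers and the 2,2-dimethylchromene tolerate dilute aqueous acid.

Step 7
Reactants: 2 (3,5-dimethoxyphenoxy)triisopropylsilane; 10 2-{2,2-dimethyl-8-[(triisopropylsilyl)oxy]-2H-chromen-6-yl}acetaldehyde
Product: 13 rac-1-{2,6-dimethoxy-4-[(triisopropylsilyl)oxy]phenyl}-2-{2,2-dimethyl-8-[(triisopropylsilyl)oxy]-2H-chromen-6-yl}ethan-1-ol, via aryllithium 11 (not isolated), via arylcerium dichloride 12 (not isolated)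
Conditions: 2, n-BuLi, THF, 0 °C → rt; anhydrous CeCl3, −78 °C; then 10, −78 °C; aq NH4Cl; chromatography on Et3N-deactivated silica
Reagents that add atoms: none
Why: Directed ortho-metalation places lithium at the one position flanked by two methoxy groups (the bulky silyloxy group is a poor director), and transmetalation to the less basic organocerium reagent favours 1,2-addition to the enolisable aldehyde over deprotonation; the carbinol centre is racemic and is destroyed in step 8.

Step 8
Reactants: 13 rac-1-{2,6-dimethoxy-4-[(triisopropylsilyl)oxy]phenyl}-2-{2,2-dimethyl-8-[(triisopropylsilyl)oxy]-2H-chromen-6-yl}ethan-1-ol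
Product: 14 1-{2,6-dimethoxy-4-[(triisopropylsilyl)oxy]phenyl}-2-{2,2-dimethyl-8-[(triisopropylsilyl)oxy]-2H-chromen-6-yl}ethan-1-one
Conditions: Dess–Martin periodinane, pyridine, CH2Cl2, 0 °C → rt
Reagents that add atoms: none
Why: Dess–Martin oxidation of the secondary benzylic alcohol to the aryl ketone is mild, and pyridine buffers the acetic acid released so that the electron-rich benzylic carbinol does not ionise and dehydrate to the stilbene.

Step 9
Reactants: 14 1-{2,6-dimethoxy-4-[(triisopropylsilyl)oxy]phenyl}-2-{2,2-dimethyl-8-[(triisopropylsilyl)oxy]-2H-chromen-6-yl}ethan-1-one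
Product: 15 2-diazo-1-{2,6-dimethoxy-4-[(triisopropylsilyl)oxy]phenyl}-2-{2,2-dimethyl-8-[(triisopropylsilyl)oxy]-2H-chromen-6-yl}ethan-1-one
Conditions: 4-acetamidobenzenesulfonyl azide (p-ABSA), DBU, MeCN, 0 °C → rt, dark
Reagents that add atoms: 4-acetamidobenzenesulfonyl azide (p-ABSA), CC(=O)Nc1ccc(cc1)S(=O)(=O)N=[N+]=[N-]
Why: Regitz diazo transfer: the methylene of a deoxybenzoin is activated by both the carbonyl and the aryl group, so DBU suffices to form the enolate, which attacks the sulfonyl azide and releases the sulfonamide to leave the α-aryl-α-diazoketone.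

Step 10
Reactants: 15 2-diazo-1-{2,6-dimethoxy-4-[(triisopropylsilyl)oxy]phenyl}-2-{2,2-dimethyl-8-[(triisopropylsilyl)oxy]-2H-chromen-6-yl}ethan-1-one
Product: 16 (3R)-5-methoxy-3-{2,2-dimethyl-8-[(triisopropylsilyl)oxy]-2H-chromen-6-yl}-7-[(triisopropylsilyl)oxy]-2,3-dihydro-4H-chromen-4-one
Conditions: Rh2(S-PTTL)4 (1 mol %), 4 Å molecular sieves, CH2Cl2 (0.01 M), slow addition of 15, 0 °C → rt; rapid chromatography on neutral silica
Reagents that add atoms: none
Why: Loss of dinitrogen from 15 at the dirhodium centre gives a rhodium-bound aryl(aroyl) carbene at the future C3, which inserts into a C–H bond of an ortho methoxy group in a concerted three-centre, hydride-transfer-like event in which the ether oxygen stabilises the positive charge building up on the methyl carbon. The reaction type is the established dirhodium-catalysed intramolecular C–H insertion next to the ether oxygen of 2-alkoxyaryl diazoketones that gives chroman-4-ones, applied here with a methyl ether as C–H donor and an aryl donor on the carbene, both of which are known partners in intramolecular insertions next to oxygen. Ring C closes by 1,6-insertion, the six ring atoms being the carbene carbon (C3), C4, C4a, C8a, O1 and the former methoxy carbon (C2), and no other C–H bond is in reach because both ortho positions of ring A carry methoxy groups and the 1,5 position is oxygen. C3 is the only new stereocentre and is under catalyst control: the chiral pocket formed by the four N-phthaloyl-tert-leucinate ligands decides which face of the carbene meets the C–H bond, and the medium is neutral so the α-aryl ketone is not enolised afterwards. The step needs C–H insertion to win over oxonium-ylide formation with 1,2-methyl shift, Wolff rearrangement, carbene dimerisation and attack on the chromene double bond; methyl is a poor migrating group so ylide formation should be reversible, the aryl donor tempers the carbene, the hindered cis-disubstituted chromene alkene is a poor partner, and slow addition at high dilution suppresses bimolecular paths. The two methoxy groups are equivalent, so no site selection is required and the one left over is the 5-OMe of the target.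

Step 11
Reactants: 16 (3R)-5-methoxy-3-{2,2-dimethyl-8-[(triisopropylsilyl)oxy]-2H-chromen-6-yl}-7-[(triisopropylsilyl)oxy]-2,3-dihydro-4H-chromen-4-one
Product: 17 (3R)-7-hydroxy-3-(8-hydroxy-2,2-dimethyl-2H-chromen-6-yl)-5-methoxy-2,3-dihydro-4H-chromen-4-one
Conditions: HF·pyridine, pyridine, THF, 0 °C → rt; pH 7 phosphate buffer
Reagents that add atoms: none
Why: Fluoride-mediated cleavage of both aryl silyl ethers in a weakly acidic, pyridine-buffered medium frees the two phenols without forming the enolate of the α-aryl ketone, so the C3 configuration should be retained, and the 5-OMe group and the chromene double bond are inert to HF·pyridine.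

Compound list
1 | 3,5-dimethoxyphenol | COc1cc(O)cc(OC)c1 | starting material
2 | (3,5-dimethoxyphenoxy)triisopropylsilane | COc1cc(O[Si](C(C)C)(C(C)C)C(C)C)cc(OC)c1 | intermediate
3 | 3,4-dihydroxybenzaldehyde | O=Cc1ccc(O)c(O)c1 | starting material
4 | 3-chloro-3-methylbut-1-yne | CC(C)(Cl)C#C | starting material
5 | 3-hydroxy-4-[(2-methylbut-3-yn-2-yl)oxy]benzaldehyde | O=Cc1ccc(OC(C)(C)C#C)c(O)c1 | intermediate
6 | 4-[(2-methylbut-3-yn-2-yl)oxy]-3-[(triisopropylsilyl)oxy]benzaldehyde | O=Cc1ccc(OC(C)(C)C#C)c(O[Si](C(C)C)(C(C)C)C(C)C)c1 | intermediate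
7 | 4-hydroxy-3-(3-methylbuta-1,2-dien-1-yl)-5-[(triisopropylsilyl)oxy]benzaldehyde (allenyl phenol, not isolated) | O=Cc1cc(C=C=C(C)C)c(O)c(O[Si](C(C)C)(C(C)C)C(C)C)c1 | intermediate
8 | 2,2-dimethyl-8-[(triisopropylsilyl)oxy]-2H-chromene-6-carbaldehyde | O=Cc1cc(O[Si](C(C)C)(C(C)C)C(C)C)c2c(c1)C=CC(C)(C)O2 | intermediate
9 | {[6-(2-methoxyethenyl)-2,2-dimethyl-2H-chromen-8-yl]oxy}triisopropylsilane (E/Z mixture) | COC=Cc1cc(O[Si](C(C)C)(C(C)C)C(C)C)c2c(c1)C=CC(C)(C)O2 | intermediate
10 | 2-{2,2-dimethyl-8-[(triisopropylsilyl)oxy]-2H-chromen-6-yl}acetaldehyde | O=CCc1cc(O[Si](C(C)C)(C(C)C)C(C)C)c2c(c1)C=CC(C)(C)O2 | intermediate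
11 | {2,6-dimethoxy-4-[(triisopropylsilyl)oxy]phenyl}lithium (not isolated) | [Li]c1c(OC)cc(O[Si](C(C)C)(C(C)C)C(C)C)cc1OC | intermediate
12 | dichloro{2,6-dimethoxy-4-[(triisopropylsilyl)oxy]phenyl}cerium (not isolated) | Cl[Ce](Cl)c1c(OC)cc(O[Si](C(C)C)(C(C)C)C(C)C)cc1OC | intermediate
13 | rac-1-{2,6-dimethoxy-4-[(triisopropylsilyl)oxy]phenyl}-2-{2,2-dimethyl-8-[(triisopropylsilyl)oxy]-2H-chromen-6-yl}ethan-1-ol (racemic carbinol) | COc1cc(O[Si](C(C)C)(C(C)C)C(C)C)cc(OC)c1C(O)Cc1cc(O[Si](C(C)C)(C(C)C)C(C)C)c2c(c1)C=CC(C)(C)O2 | intermediate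
14 | 1-{2,6-dimethoxy-4-[(triisopropylsilyl)oxy]phenyl}-2-{2,2-dimethyl-8-[(triisopropylsilyl)oxy]-2H-chromen-6-yl}ethan-1-one | COc1cc(O[Si](C(C)C)(C(C)C)C(C)C)cc(OC)c1C(=O)Cc1cc(O[Si](C(C)C)(C(C)C)C(C)C)c2c(c1)C=CC(C)(C)O2 | intermediate
15 | 2-diazo-1-{2,6-dimethoxy-4-[(triisopropylsilyl)oxy]phenyl}-2-{2,2-dimethyl-8-[(triisopropylsilyl)oxy]-2H-chromen-6-yl}ethan-1-one | COc1cc(O[Si](C(C)C)(C(C)C)C(C)C)cc(OC)c1C(=O)C(=[N+]=[N-])c1cc(O[Si](C(C)C)(C(C)C)C(C)C)c2c(c1)C=CC(C)(C)O2 | intermediate
16 | (3R)-5-methoxy-3-{2,2-dimethyl-8-[(triisopropylsilyl)oxy]-2H-chromen-6-yl}-7-[(triisopropylsilyl)oxy]-2,3-dihydro-4H-chromen-4-one | COc1cc(O[Si](C(C)C)(C(C)C)C(C)C)cc2c1C(=O)[C@H](c1cc(O[Si](C(C)C)(C(C)C)C(C)C)c3c(c1)C=CC(C)(C)O3)CO2 | intermediate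
17 | (3R)-7-hydroxy-3-(8-hydroxy-2,2-dimethyl-2H-chromen-6-yl)-5-methoxy-2,3-dihydro-4H-chromen-4-one | COc1cc(O)cc2c1C(=O)[C@H](c1cc(O)c3c(c1)C=CC(C)(C)O3)CO2 | target

Total steps: 11. Longest linear sequence: 10 steps (steps 2 to 11, from 3,4-dihydroxybenzaldehyde 3).

Steps most likely to fail

1. Step 10. Attack of the carbene on a methoxy oxygen followed by 1,2-methyl shift could outrun insertion into the primary C–H bond, or the C–H bond could approach both carbene faces with little discrimination, leaving low enantiomeric purity. The fallback sets out from 14 and comes back at 16, bypassing steps 9 and 10. One ortho methoxy group of 14 would be cleaved by chelation-assisted demethylation with MgI2·OEt2 in toluene at 70 °C to give 1-{2-hydroxy-6-methoxy-4-[(triisopropylsilyl)oxy]phenyl}-2-{2,2-dimethyl-8-[(triisopropylsilyl)oxy]-2H-chromen-6-yl}ethan-1-one F1. Heating F1 with N,N-dimethylformamide dimethyl acetal would close the pyranone and give the isoflavone 5-methoxy-3-{2,2-dimethyl-8-[(triisopropylsilyl)oxy]-2H-chromen-6-yl}-7-[(triisopropylsilyl)oxy]-4H-chromen-4-one F2. Asymmetric transfer hydrogenation with RuCl[(R,R)-TsDPEN](p-cymene) and HCO2H/Et3N would reduce the C2–C3 double bond and then the ketone, with dynamic kinetic resolution of the base-labile C3 centre. This should give the cis alcohol (3R,4R)-5-methoxy-3-{2,2-dimethyl-8-[(triisopropylsilyl)oxy]-2H-chromen-6-yl}-7-[(triisopropylsilyl)oxy]-3,4-dihydro-2H-chromen-4-ol F3; the (R,R) ligand is expected by analogy with simple aryl ketones to give 4R and hence 3R, and this is to be verified. Pyridine-buffered Dess–Martin oxidation of the carbinol then returns 16 without touching C3.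

2. Step 7. The aryl metal may deprotonate the arylacetaldehyde at its benzylic α-position instead of adding, the aldehyde may self-condense, or the electron-rich benzylic carbinol may dehydrate during isolation. The fallback sets out from 10 and comes back at 14, bypassing 13 and step 8. Pinnick oxidation of 10 (NaClO2, NaH2PO4, 2-methylbut-2-ene, t-BuOH/H2O) would give 2-{2,2-dimethyl-8-[(triisopropylsilyl)oxy]-2H-chromen-6-yl}acetic acid F4. Coupling with N,O-dimethylhydroxylamine hydrochloride (EDC·HCl, i-Pr2NEt, CH2Cl2) would give N-methoxy-N-methyl-2-{2,2-dimethyl-8-[(triisopropylsilyl)oxy]-2H-chromen-6-yl}acetamide F5. Acylation of aryllithium 11 (from 2 and n-BuLi, THF, −78 °C) with F5 in a Weinreb ketone synthesis should then deliver ketone 14 directly.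

3. Step 9. Deprotonation of the hindered, electron-rich benzylic methylene by DBU may be too slow for clean diazo transfer, or the diazo compound may decompose on prolonged exposure to base. The fallback sets out from 14 and comes back at 15. Riley oxidation of 14 with SeO2 in dioxane/H2O at 90 °C would give 1-{2,6-dimethoxy-4-[(triisopropylsilyl)oxy]phenyl}-2-{2,2-dimethyl-8-[(triisopropylsilyl)oxy]-2H-chromen-6-yl}ethane-1,2-dione F6. Condensation with TsNHNH2 (THF/MeOH, cat. AcOH) should occur at the carbonyl next to the chromene ring, because the other carbonyl is shielded by two ortho methoxy groups. This would give N'-(2-{2,6-dimethoxy-4-[(triisopropylsilyl)oxy]phenyl}-1-{2,2-dimethyl-8-[(triisopropylsilyl)oxy]-2H-chromen-6-yl}-2-oxoethylidene)-4-methylbenzenesulfonohydrazide F7. Bamford–Stevens elimination of sulfinate from F7 (aq NaOH, CH2Cl2, rt) then gives 15.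

Further compounds
F1 | step 10 | 1-{2-hydroxy-6-methoxy-4-[(triisopropylsilyl)oxy]phenyl}-2-{2,2-dimethyl-8-[(triisopropylsilyl)oxy]-2H-chromen-6-yl}ethan-1-one | COc1cc(O[Si](C(C)C)(C(C)C)C(C)C)cc(O)c1C(=O)Cc1cc(O[Si](C(C)C)(C(C)C)C(C)C)c2c(c1)C=CC(C)(C)O2
F2 | step 10 | 5-methoxy-3-{2,2-dimethyl-8-[(triisopropylsilyl)oxy]-2H-chromen-6-yl}-7-[(triisopropylsilyl)oxy]-4H-chromen-4-one | COc1cc(O[Si](C(C)C)(C(C)C)C(C)C)cc2c1C(=O)C(c1cc(O[Si](C(C)C)(C(C)C)C(C)C)c3c(c1)C=CC(C)(C)O3)=CO2
F3 | step 10 | (3R,4R)-5-methoxy-3-{2,2-dimethyl-8-[(triisopropylsilyl)oxy]-2H-chromen-6-yl}-7-[(triisopropylsilyl)oxy]-3,4-dihydro-2H-chromen-4-ol | COc1cc(O[Si](C(C)C)(C(C)C)C(C)C)cc2c1[C@H](O)[C@H](c1cc(O[Si](C(C)C)(C(C)C)C(C)C)c3c(c1)C=CC(C)(C)O3)CO2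
F4 | step 7 | 2-{2,2-dimethyl-8-[(triisopropylsilyl)oxy]-2H-chromen-6-yl}acetic acid | OC(=O)Cc1cc(O[Si](C(C)C)(C(C)C)C(C)C)c2c(c1)C=CC(C)(C)O2
F5 | step 7 | N-methoxy-N-methyl-2-{2,2-dimethyl-8-[(triisopropylsilyl)oxy]-2H-chromen-6-yl}acetamide | CON(C)C(=O)Cc1cc(O[Si](C(C)C)(C(C)C)C(C)C)c2c(c1)C=CC(C)(C)O2
F6 | step 9 | 1-{2,6-dimethoxy-4-[(triisopropylsilyl)oxy]phenyl}-2-{2,2-dimethyl-8-[(triisopropylsilyl)oxy]-2H-chromen-6-yl}ethane-1,2-dione | COc1cc(O[Si](C(C)C)(C(C)C)C(C)C)cc(OC)c1C(=O)C(=O)c1cc(O[Si](C(C)C)(C(C)C)C(C)C)c2c(c1)C=CC(C)(C)O2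
F7 | step 9 | N'-(2-{2,6-dimethoxy-4-[(triisopropylsilyl)oxy]phenyl}-1-{2,2-dimethyl-8-[(triisopropylsilyl)oxy]-2H-chromen-6-yl}-2-oxoethylidene)-4-methylbenzenesulfonohydrazide | COc1cc(O[Si](C(C)C)(C(C)C)C(C)C)cc(OC)c1C(=O)C(=NNS(=O)(=O)c1ccc(C)cc1)c1cc(O[Si](C(C)C)(C(C)C)C(C)C)c2c(c1)C=CC(C)(C)O2
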